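**Plan**

- Numbering used below: ring carbons C1–C10 (C1=C10, ester carbon C14 on C10, methyl C15 on C4, oxygens on C6, C8, C9), lactone carbons C11–C13. Retrosynthetic cuts, in order: Si–O at C9; the epoxide oxygen (back to C4=C5); the C8–O ester bond with inversion at C8; O–C6 together with C7–C11 (partner 2-bromoacrylic acid); C6=C7 (ring closure); C10–C14; C8–C9; C9–C10; C5–C6 and C3–C4.
- Forward: the chain C10–C1–C2–C3–C4(C15)=C5–C6 is assembled in one pot from a butynyl Grignard reagent, propyne and vinyl bromide, and formylated to the ynal (C9). It is joined to C7–C8 by alkoxyallylboration; the alkyne becomes the enoate by syn hydrostannation, iodination and methoxycarbonylation; the ten-membered ring closes at C6=C7 by metathesis. The γ-lactone is then built on the ring, followed by esterification, epoxidation and desilylation.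
- Enabling feature: in the target the lactone oxygen on C6 and the C7–C11 bond are cis on the ten-membered ring, and C6 is flanked by the cis-4,5-epoxide. This is the retron of a cyclic (4Z,6Z)-1,3-diene C4=C5–C6=C7: its C6=C7 bond can take up C11 and a carboxylate oxygen syn through an η3-allylpalladium on C4–C6, and the surviving C4=C5 bond becomes the epoxide.
- Stereochemistry: C8 and C9 come from a reagent-controlled (Z)-alkoxyallylboration, with C9 corrected by Mitsunobu inversion. C8 is carried as its 8R epimer, a temporary control element whose outward hydroxyl steers C7 and C6 in the lactone-forming step, and is inverted to 8S when the angelate is put on. C4 and C5 come from peripheral epoxidation trans to the C6 oxygen. Olefin geometries come from syn-carbocupration, syn-hydrostannation and the ring.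

Key step: step 12

**Route**

Step 1
Reactants: 1 (4-bromobut-1-yn-1-yl)trimethylsilane; 2 propyne; 3 vinyl bromide
Product: 8 trimethyl[(5Z)-5-methylocta-5,7-dien-1-yn-1-yl]silane, via Grignard reagent 4 (not isolated), via alkylcopper 5 (not isolated), via alkenylcopper 6 (not isolated), via alkenylzinc bromide 7 (not isolated)
Conditions: Mg, THF, rt; CuBr·SMe2, Et2O/Me2S, −45 °C; propyne, −25 °C; ZnBr2, Pd(PPh3)4 (cat.), vinyl bromide, THF, −20 °C to rt
Reagents that add atoms: none
Why: syn-carbocupration of propyne by the alkylcopper·MgBr2 reagent (Normant carbocupration) places the chain and copper cis on the new C4=C5 bond, and the alkenylcopper is coupled with retention through zinc under Pd(PPh3)4 catalysis (Negishi coupling), which should give the (Z)-trisubstituted diene.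

Step 2
Reactants: 8 trimethyl[(5Z)-5-methylocta-5,7-dien-1-yn-1-yl]silane
Product: 9 (5Z)-5-methylocta-5,7-dien-1-yne
Conditions: K2CO3 (cat.), MeOH, rt
Reagents that add atoms: none
Why: methanolysis of the C(sp)–Si bond with catalytic K2CO3 is a standard protodesilylation that should leave the diene untouched.

Step 3
Reactants: 9 (5Z)-5-methylocta-5,7-dien-1-yne
Product: 11 (6Z)-6-methylnona-6,8-dien-2-ynal, via lithium acetylide 10 (not isolated)
Conditions: n-BuLi, THF, −78 °C; DMF, −78 to 0 °C; inverse quench into aq KH2PO4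
Reagents that add atoms: N,N-dimethylformamide CN(C)C=O
Why: deprotonation of the terminal alkyne and formylation of the lithium acetylide with DMF is the standard route to ynals, the aldehyde being released on the buffered quench.

Step 4
Reactants: 11 (6Z)-6-methylnona-6,8-dien-2-ynal; 12 3-(methoxymethoxy)prop-1-ene
Product: 16 (3R,4R,9Z)-3-(methoxymethoxy)-9-methyldodeca-1,9,11-trien-5-yn-4-ol, via allyllithium 13 (not isolated), via allylborane 14 (not isolated), via borinate 15 (not isolated)
Conditions: 12, s-BuLi, THF, −78 °C; (−)-Ipc2BOMe; BF3·OEt2; then 11, −78 °C; NaOH, H2O2, 0 °C to rt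
Reagents that add atoms: none
Why: the (Z)-γ-alkoxyallylborane adds through a closed chair transition state (asymmetric alkoxyallylboration), the Z geometry giving the syn diol monoether and the isopinocampheyl groups derived from (+)-α-pinene directing attack to the Si face of the ynal, which should set C8 and C9 as 3R and 4R.

Step 5
Reactants: 16 (3R,4R,9Z)-3-(methoxymethoxy)-9-methyldodeca-1,9,11-trien-5-yn-4-ol
Product: 17 (3R,4S,9Z)-3-(methoxymethoxy)-9-methyldodeca-1,9,11-trien-5-yn-4-yl 4-nitrobenzoate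
Conditions: 4-O2NC6H4CO2H, PPh3, DIAD, THF, 0 °C
Reagents that add atoms: 4-nitrobenzoic acid OC(=O)c1ccc(cc1)[N+](=O)[O-]
Why: Mitsunobu esterification of the secondary propargylic alcohol proceeds by SN2 displacement of the oxyphosphonium group and should invert C9 (4R to 4S), giving the anti (erythro) C8/C9 array that the later steps need.

Step 6
Reactants: 17 (3R,4S,9Z)-3-(methoxymethoxy)-9-methyldodeca-1,9,11-trien-5-yn-4-yl 4-nitrobenzoate
Product: 18 (3R,4S,9Z)-3-(methoxymethoxy)-9-methyldodeca-1,9,11-trien-5-yn-4-ol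
Conditions: K2CO3, MeOH, 0 °C
Reagents that add atoms: none
Why: K2CO3/MeOH transesterification removes the activated 4-nitrobenzoate without touching the methoxymethyl ether, the alkyne or the diene.

Step 7
Reactants: 18 (3R,4S,9Z)-3-(methoxymethoxy)-9-methyldodeca-1,9,11-trien-5-yn-4-ol
Product: 20 (3R,4R,5E,9Z)-5-iodo-3-(methoxymethoxy)-9-methyldodeca-1,5,9,11-tetraen-4-ol, via alkenylstannane 19 (not isolated)
Conditions: Bu3SnH (slow addition), PdCl2(PPh3)2 (cat.), THF, 0 °C; then I2, CH2Cl2, 0 °C
Reagents that add atoms: iodine II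
Why: palladium-catalysed hydrostannation adds H and Sn syn across the alkyne, which reacts far faster than the alkenes, with tin on the carbon next to the free propargylic hydroxyl, and iododestannylation with retention should give the alkenyl iodide in which C9 and C2 are cis.

Step 8
Reactants: 20 (3R,4R,5E,9Z)-5-iodo-3-(methoxymethoxy)-9-methyldodeca-1,5,9,11-tetraen-4-ol
Product: 21 methyl (2E,6Z)-2-[(1S,2R)-1-hydroxy-2-(methoxymethoxy)but-3-en-1-yl]-6-methylnona-2,6,8-trienoate
Conditions: CO (1 atm), MeOH, Et3N, PdCl2(PPh3)2 (cat.), DMF, 50 °C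
Reagents that add atoms: carbon monoxide [C-]#[O+]; methanol CO
Why: palladium-catalysed methoxycarbonylation of the alkenyl iodide (oxidative addition, CO insertion, methanolysis) keeps the olefin geometry and installs C14, the C8 oxygen being masked so that it cannot capture the acylpalladium.

Step 9
Reactants: 21 methyl (2E,6Z)-2-[(1S,2R)-1-hydroxy-2-(methoxymethoxy)but-3-en-1-yl]-6-methylnona-2,6,8-trienoate
Product: 22 methyl (2E,6Z)-2-[(1S,2R)-1-{[tert-butyl(dimethyl)silyl]oxy}-2-(methoxymethoxy)but-3-en-1-yl]-6-methylnona-2,6,8-trienoate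
Conditions: TBSOTf, 2,6-lutidine, CH2Cl2, −78 to 0 °C
Reagents that add atoms: tert-butyldimethylsilyl trifluoromethanesulfonate CC(C)(C)[Si](C)(C)OS(=O)(=O)C(F)(F)F
Why: silyl triflate with a hindered base is the standard silylation for a hindered secondary allylic alcohol and should protect C9–OH until the last step.

Step 10
Reactants: 22 methyl (2E,6Z)-2-[(1S,2R)-1-{[tert-butyl(dimethyl)silyl]oxy}-2-(methoxymethoxy)but-3-en-1-yl]-6-methylnona-2,6,8-trienoate
Product: 23 methyl (2E,6Z)-2-[(1S,2R)-1-{[tert-butyl(dimethyl)silyl]oxy}-2-hydroxybut-3-en-1-yl]-6-methylnona-2,6,8-trienoate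
Conditions: Me2BBr, CH2Cl2, −78 °C; then aq NaHCO3
Reagents that add atoms: none
Why: Me2BBr cleaves the acetal C–O bond of methoxymethyl ethers at −78 °C (Lewis-acid acetal cleavage), conditions that the secondary silyl ether, the enoate and the diene should survive.

Step 11
Reactants: 23 methyl (2E,6Z)-2-[(1S,2R)-1-{[tert-butyl(dimethyl)silyl]oxy}-2-hydroxybut-3-en-1-yl]-6-methylnona-2,6,8-trienoate
Product: 24 methyl (1E,5Z,7Z,9R,10S)-10-{[tert-butyl(dimethyl)silyl]oxy}-9-hydroxy-5-methylcyclodeca-1,5,7-triene-1-carboxylate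
Conditions: second-generation Grubbs catalyst (10 mol %), CH2Cl2 (1 mM), 40 °C
Reagents that add atoms: none
Why: ene–diene ring-closing metathesis at high dilution engages only the two terminal CH2= groups (the trisubstituted C4=C5 and C1=C10 bonds are inert), the allylic hydroxyl speeds loading of ruthenium on the C7 vinyl group, and a ten-membered ring that already holds two cis olefins should close to the less strained (7Z) isomer.

Step 12
Reactants: 24 methyl (1E,5Z,7Z,9R,10S)-10-{[tert-butyl(dimethyl)silyl]oxy}-9-hydroxy-5-methylcyclodeca-1,5,7-triene-1-carboxylate; 25 2-bromoacrylic acid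
Product: 26 methyl (3aR,4R,5S,6E,10Z,11aS)-5-{[tert-butyl(dimethyl)silyl]oxy}-4-hydroxy-10-methyl-3-methylidene-2-oxo-2,3,3a,4,5,8,9,11a-octahydrocyclodeca[b]furan-6-carboxylate
Conditions: 25 (1.5 equiv), Pd(OAc)2 (10 mol %), tri(2-furyl)phosphine (20 mol %), Ag2CO3 (1.5 equiv), MeCN, 60 °C
Reagents that add atoms: none
Why: Proposed new method: zerovalent palladium inserts into the C–Br bond of 25, the cationic alkenylpalladium (bromide removed as AgBr) binds the C8 hydroxyl and adds syn across C6=C7 with C11 going to the diene terminus C7 and palladium to C6, where it is held as an η3-allyl over C4–C5–C6, and the palladium-bound carboxylate then closes the C6–O bond by inner-sphere reductive elimination on the same face, so that a net syn 1,2-carbo-oxygenation of the (Z)-alkene gives the cis-fused lactone and returns zerovalent palladium. The closest known reaction type is the palladium-catalysed heteroannulation of 1,3-dienes by aryl or alkenyl halides that carry a carboxylic acid or hydroxyl group (Larock heteroannulation); the use of 2-bromoacrylic acid on a macrocyclic trisubstituted diene to give an α-methylene-γ-butyrolactone is the new element. The γ-lactone closes in the 5-exo mode on the allyl terminus C6, since attack at C4 would need a seven-membered ring at a fully substituted carbon. C7 is set by the C8 carbinol: in the ten-membered (Z)-allylic alcohol H8 should eclipse the C6=C7 bond, the hydroxyl points to the outer face and the ring chain through C9 blocks the inner face, so that peripheral, hydroxyl-assisted attack places C11 trans to the 8-oxygen as in 26, the same sense as in the hydroxyl-directed epoxidation of eight- and nine-membered (Z)-cycloalkenols; C6 follows from C7 through the syn course of insertion and C–O closure. The step needs site selectivity (C6=C7, not the C1=C10 enoate), regioselectivity (C11 to C7) and chemoselectivity against β-hydride loss: the electron-poor trisubstituted enoate inserts slowly, the disubstituted diene terminus C7 is the less hindered one, no syn β-hydrogen remains at C7 after insertion, and chloride-free conditions with Ag2CO3 keep the carboxylate on palladium.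

Step 13
Reactants: 26 methyl (3aR,4R,5S,6E,10Z,11aS)-5-{[tert-butyl(dimethyl)silyl]oxy}-4-hydroxy-10-methyl-3-methylidene-2-oxo-2,3,3a,4,5,8,9,11a-octahydrocyclodeca[b]furan-6-carboxylate; 27 angelic acid
Product: 28 methyl (3aS,4S,5S,6E,10Z,11aS)-5-{[tert-butyl(dimethyl)silyl]oxy}-10-methyl-3-methylidene-4-{[(2Z)-2-methylbut-2-enoyl]oxy}-2-oxo-2,3,3a,4,5,8,9,11a-octahydrocyclodeca[b]furan-6-carboxylate
Conditions: 27, PPh3, DIAD (betaine pre-formed), toluene, 0 °C to rt
Reagents that add atoms: none
Why: Mitsunobu esterification displaces the activated C8 oxygen by SN2 and should turn the helper 8R carbinol into the 8S angelate of the target in one operation, the betaine being pre-formed so that free PPh3 neither adds to the α-methylene lactone nor isomerises the angelate.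

Step 14
Reactants: 28 methyl (3aS,4S,5S,6E,10Z,11aS)-5-{[tert-butyl(dimethyl)silyl]oxy}-10-methyl-3-methylidene-4-{[(2Z)-2-methylbut-2-enoyl]oxy}-2-oxo-2,3,3a,4,5,8,9,11a-octahydrocyclodeca[b]furan-6-carboxylate
Product: 29 methyl (1R,2S,4R,7E,9S,10S,11S)-9-{[tert-butyl(dimethyl)silyl]oxy}-4-methyl-10-{[(2Z)-2-methylbut-2-enoyl]oxy}-12-methylidene-13-oxo-3,14-dioxatricyclo[9.3.0.0(2,4)]tetradec-7-ene-8-carboxylate
Conditions: mCPBA, NaHCO3, CH2Cl2, 0 °C
Reagents that add atoms: 3-chloroperoxybenzoic acid OOC(=O)c1cccc(Cl)c1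
Why: peracid epoxidation (Prilezhaev reaction) should attack only the electron-rich trisubstituted C4=C5 bond, and with H6 eclipsing that bond the peracid should come from the outer face, trans to the C6 lactone oxygen, which sets C4 and C5 as in the target.

Step 15
Reactants: 29 methyl (1R,2S,4R,7E,9S,10S,11S)-9-{[tert-butyl(dimethyl)silyl]oxy}-4-methyl-10-{[(2Z)-2-methylbut-2-enoyl]oxy}-12-methylidene-13-oxo-3,14-dioxatricyclo[9.3.0.0(2,4)]tetradec-7-ene-8-carboxylate
Product: 30 methyl (1R,2S,4R,7E,9S,10S,11R)-9-hydroxy-4-methyl-10-{[(2Z)-2-methylbut-2-enoyl]oxy}-12-methylidene-13-oxo-3,14-dioxatricyclo[9.3.0.0(2,4)]tetradec-7-ene-8-carboxylate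
Conditions: HF·pyridine, pyridine, THF, 0 °C to rt
Reagents that add atoms: none
Why: buffered HF·pyridine removes the secondary silyl ether (fluoride desilylation) and should not open the epoxide, whose transannular partner C1=C10 is deactivated by the ester, or add to the unsaturated esters.

**Compound list**

1 | (4-bromobut-1-yn-1-yl)trimethylsilane | C[Si](C)(C)C#CCCBr | starting material
2 | propyne | CC#C | starting material
3 | vinyl bromide (bromoethene) | C=CBr | starting material
4 | [4-(trimethylsilyl)but-3-yn-1-yl]magnesium bromide | C[Si](C)(C)C#CCC[Mg]Br | intermediate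
5 | [4-(trimethylsilyl)but-3-yn-1-yl]copper (MgBr2 complex) | C[Si](C)(C)C#CCC[Cu] | intermediate
6 | [(1Z)-2-methyl-6-(trimethylsilyl)hex-1-en-5-yn-1-yl]copper | C[Si](C)(C)C#CCC/C(C)=C\[Cu] | intermediate
7 | [(1Z)-2-methyl-6-(trimethylsilyl)hex-1-en-5-yn-1-yl]zinc bromide | C[Si](C)(C)C#CCC/C(C)=C\[Zn]Br | intermediate
8 | trimethyl[(5Z)-5-methylocta-5,7-dien-1-yn-1-yl]silane | C[Si](C)(C)C#CCC/C(C)=C\C=C | intermediate
9 | (5Z)-5-methylocta-5,7-dien-1-yne | C#CCC/C(C)=C\C=C | intermediate
10 | lithium (5Z)-5-methylocta-5,7-dien-1-yn-1-ide | [Li]C#CCC/C(C)=C\C=C | intermediate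
11 | (6Z)-6-methylnona-6,8-dien-2-ynal | O=CC#CCC/C(C)=C\C=C | intermediate
12 | 3-(methoxymethoxy)prop-1-ene (allyl methoxymethyl ether) | C=CCOCOC | starting material
13 | [(2Z)-3-(methoxymethoxy)prop-2-en-1-yl]lithium | [Li]C/C=C\OCOC | intermediate
14 | [(2Z)-3-(methoxymethoxy)prop-2-en-1-yl]bis(isopinocampheyl)borane, isopinocampheyl groups as in (−)-Ipc2BOMe | COCO/C=C\CB([C@@H]1C[C@@H]2C[C@H]([C@H]1C)C2(C)C)[C@@H]1C[C@@H]2C[C@H]([C@H]1C)C2(C)C | intermediate
15 | (3R,4R,9Z)-3-(methoxymethoxy)-9-methyldodeca-1,9,11-trien-5-yn-4-yl bis(isopinocampheyl)borinate | C=C[C@@H](OCOC)[C@H](OB([C@@H]1C[C@@H]2C[C@H]([C@H]1C)C2(C)C)[C@@H]1C[C@@H]2C[C@H]([C@H]1C)C2(C)C)C#CCC/C(C)=C\C=C | intermediate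
16 | (3R,4R,9Z)-3-(methoxymethoxy)-9-methyldodeca-1,9,11-trien-5-yn-4-ol | C=C[C@@H](OCOC)[C@H](O)C#CCC/C(C)=C\C=C | intermediate
17 | (3R,4S,9Z)-3-(methoxymethoxy)-9-methyldodeca-1,9,11-trien-5-yn-4-yl 4-nitrobenzoate | C=C[C@@H](OCOC)[C@@H](OC(=O)c1ccc(cc1)[N+](=O)[O-])C#CCC/C(C)=C\C=C | intermediate
18 | (3R,4S,9Z)-3-(methoxymethoxy)-9-methyldodeca-1,9,11-trien-5-yn-4-ol | C=C[C@@H](OCOC)[C@@H](O)C#CCC/C(C)=C\C=C | intermediate
19 | (3R,4R,5E,9Z)-3-(methoxymethoxy)-9-methyl-5-(tributylstannyl)dodeca-1,5,9,11-tetraen-4-ol | C=C[C@@H](OCOC)[C@@H](O)/C([Sn](CCCC)(CCCC)CCCC)=C\CC/C(C)=C\C=C | intermediate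
20 | (3R,4R,5E,9Z)-5-iodo-3-(methoxymethoxy)-9-methyldodeca-1,5,9,11-tetraen-4-ol | C=C[C@@H](OCOC)[C@@H](O)/C(I)=C\CC/C(C)=C\C=C | intermediate
21 | methyl (2E,6Z)-2-[(1S,2R)-1-hydroxy-2-(methoxymethoxy)but-3-en-1-yl]-6-methylnona-2,6,8-trienoate | C=C[C@@H](OCOC)[C@@H](O)/C(C(=O)OC)=C\CC/C(C)=C\C=C | intermediate
22 | methyl (2E,6Z)-2-[(1S,2R)-1-{[tert-butyl(dimethyl)silyl]oxy}-2-(methoxymethoxy)but-3-en-1-yl]-6-methylnona-2,6,8-trienoate | C=C[C@@H](OCOC)[C@@H](O[Si](C)(C)C(C)(C)C)/C(C(=O)OC)=C\CC/C(C)=C\C=C | intermediate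
23 | methyl (2E,6Z)-2-[(1S,2R)-1-{[tert-butyl(dimethyl)silyl]oxy}-2-hydroxybut-3-en-1-yl]-6-methylnona-2,6,8-trienoate | C=C[C@@H](O)[C@@H](O[Si](C)(C)C(C)(C)C)/C(C(=O)OC)=C\CC/C(C)=C\C=C | intermediate
24 | methyl (1E,5Z,7Z,9R,10S)-10-{[tert-butyl(dimethyl)silyl]oxy}-9-hydroxy-5-methylcyclodeca-1,5,7-triene-1-carboxylate | O[C@H]1[C@@H](O[Si](C)(C)C(C)(C)C)/C(C(=O)OC)=C\CC/C(C)=C\C=C/1 | intermediate
25 | 2-bromoacrylic acid (2-bromoprop-2-enoic acid) | C=C(Br)C(=O)O | starting material
26 | methyl (3aR,4R,5S,6E,10Z,11aS)-5-{[tert-butyl(dimethyl)silyl]oxy}-4-hydroxy-10-methyl-3-methylidene-2-oxo-2,3,3a,4,5,8,9,11a-octahydrocyclodeca[b]furan-6-carboxylate (cis-fused lactone, 8-epi alcohol) | C=C1C(=O)O[C@@H]2[C@H]1[C@@H](O)[C@@H](O[Si](C)(C)C(C)(C)C)/C(C(=O)OC)=C\CC/C(C)=C\2 | intermediate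
27 | angelic acid ((2Z)-2-methylbut-2-enoic acid) | C/C=C(/C)C(=O)O | starting material
28 | methyl (3aS,4S,5S,6E,10Z,11aS)-5-{[tert-butyl(dimethyl)silyl]oxy}-10-methyl-3-methylidene-4-{[(2Z)-2-methylbut-2-enoyl]oxy}-2-oxo-2,3,3a,4,5,8,9,11a-octahydrocyclodeca[b]furan-6-carboxylate | C=C1C(=O)O[C@@H]2[C@H]1[C@H](OC(=O)/C(C)=C\C)[C@@H](O[Si](C)(C)C(C)(C)C)/C(C(=O)OC)=C\CC/C(C)=C\2 | intermediate
29 | methyl (1R,2S,4R,7E,9S,10S,11S)-9-{[tert-butyl(dimethyl)silyl]oxy}-4-methyl-10-{[(2Z)-2-methylbut-2-enoyl]oxy}-12-methylidene-13-oxo-3,14-dioxatricyclo[9.3.0.0(2,4)]tetradec-7-ene-8-carboxylate | C=C1C(=O)O[C@@H]2[C@H]1[C@H](OC(=O)/C(C)=C\C)[C@@H](O[Si](C)(C)C(C)(C)C)/C(C(=O)OC)=C\CC[C@@]1(C)O[C@@H]21 | intermediate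
30 | methyl (1R,2S,4R,7E,9S,10S,11R)-9-hydroxy-4-methyl-10-{[(2Z)-2-methylbut-2-enoyl]oxy}-12-methylidene-13-oxo-3,14-dioxatricyclo[9.3.0.0(2,4)]tetradec-7-ene-8-carboxylate | C=C1C(=O)O[C@@H]2[C@H]1[C@H](OC(=O)/C(C)=C\C)[C@@H](O)/C(C(=O)OC)=C\CC[C@@]1(C)O[C@@H]21 | target

**Count and risks**

Total step count: 15. Longest linear sequence: 15 steps (1 to 30).

Steps most likely to fail:

1. Step 12 (Proposed new method). What may go wrong: insertion of the alkenylpalladium on the inner face or at C4, β-hydride loss from the allyl complex to a triene, or outer-sphere C–O closure leading to the trans-fused lactone.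

2. Step 11. What may go wrong: oligomerisation by intermolecular metathesis, chelation of the ruthenium alkylidene by the C14 ester carbonyl, or closure to the (7E) isomer. Fallback: the ring is closed before the conjugated ester exists and the ester is put on the ring afterwards. Setting out from 20, silylation (TBSOTf, 2,6-lutidine) should give the silyl ether F1, Me2BBr the allylic alcohol F2, and ring-closing metathesis of this iodo tetraene the cyclic alkenyl iodide F3. Methoxycarbonylation of F3 (CO, MeOH, Et3N, PdCl2(PPh3)2) comes back to the route at 24.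

3. Step 13. What may go wrong: no displacement at the hindered C8 (recovered alcohol or elimination toward C9), or phosphine-induced isomerisation of the angelate to the tiglate. Fallback: a sulfonate displacement that sets out from 26. Tf2O and pyridine (CH2Cl2, −40 °C) should give the triflate F4, which is displaced with inversion by cesium angelate F5 (made from 27 and Cs2CO3) with 18-crown-6 in toluene, coming back to the route at 28.

Further compounds
F1 | step 11 | (3R,4R,5E,9Z)-4-{[tert-butyl(dimethyl)silyl]oxy}-5-iodo-3-(methoxymethoxy)-9-methyldodeca-1,5,9,11-tetraene | C=C[C@@H](OCOC)[C@@H](O[Si](C)(C)C(C)(C)C)/C(I)=C\CC/C(C)=C\C=C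
F2 | step 11 | (3R,4R,5E,9Z)-4-{[tert-butyl(dimethyl)silyl]oxy}-5-iodo-9-methyldodeca-1,5,9,11-tetraen-3-ol | C=C[C@@H](O)[C@@H](O[Si](C)(C)C(C)(C)C)/C(I)=C\CC/C(C)=C\C=C
F3 | step 11 | (1R,2R,3E,7Z,9Z)-2-{[tert-butyl(dimethyl)silyl]oxy}-3-iodo-7-methylcyclodeca-3,7,9-trien-1-ol | O[C@H]1[C@@H](O[Si](C)(C)C(C)(C)C)/C(I)=C\CC/C(C)=C\C=C/1
F4 | step 13 | methyl (3aS,4R,5S,6E,10Z,11aS)-5-{[tert-butyl(dimethyl)silyl]oxy}-10-methyl-3-methylidene-2-oxo-4-{[(trifluoromethyl)sulfonyl]oxy}-2,3,3a,4,5,8,9,11a-octahydrocyclodeca[b]furan-6-carboxylate | C=C1C(=O)O[C@@H]2[C@H]1[C@@H](OS(=O)(=O)C(F)(F)F)[C@@H](O[Si](C)(C)C(C)(C)C)/C(C(=O)OC)=C\CC/C(C)=C\2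
F5 | step 13 | cesium (2Z)-2-methylbut-2-enoate | C/C=C(/C)C(=O)[O-].[Cs+]
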